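## Retrosynthetic overview
1. C3–O(acyl) bond (key step): the target is cut into linoleic acid and a terminal allenyl-diyne. An enantioselective Rh-catalysed hydroacyloxylation makes this bond, the vinyl group and the C3 stereocentre together.
2. C3–C4 bond: the allenyl-diyne comes from a terminal 1,3-diyne and propargyl bromide by a Pd/Cu SN2′-type coupling.
3. C7–C8 bond: the diyne comes from a 2,3-epoxy triflate and lithium (trimethylsilyl)butadiynide.
4. The oxirane is the only ring and is formed first, by Sharpless epoxidation of (E)-dec-2-en-1-ol, which sets C9 and C10.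

Numbering: heptadecane numbering of the alcohol part. C1=C2 is the vinyl group, C3 the carbinol carbon, C4–C7 the diyne, C8 the CH2, C9/C10 the oxirane and C11–C17 the heptyl chain.

Assumption 1: the SMILES is read literally as 3S with a trans (9R,10R) oxirane, which differs from the 3R / cis-(9R,10S) pattern of natural panaxydol.

Assumption 2: the route is written for the DIOP antipode that gives 3S. The facial sense is unknown for a diynyl allene, so it is checked on the first run (methanolysis of an aliquot, Mosher esters). The two antipodes are equally available.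

## Route

Step 1
Reactants: 1 (E)-dec-2-en-1-ol
Product: 2 [(2R,3R)-3-heptyloxiran-2-yl]methanol
Conditions: Ti(OiPr)4 (5 mol %), D-(−)-diethyl tartrate (6 mol %), t-BuOOH (2 equiv, in decane), 4 Å MS, CH2Cl2, −20 °C; crystallisation from hexane at −20 °C
Reagents that add atoms: tert-butyl hydroperoxide, CC(C)(C)OO
Why: In this Katsuki–Sharpless asymmetric epoxidation the titanium-bound allylic alcohol takes oxygen on the face dictated by D-(−)-tartrate (the antipode of the 2S,3S outcome given by L-(+)-tartrate with E-allylic alcohols), and the syn-stereospecific transfer turns the E-alkene into the trans (2R,3R) oxirane, which becomes C9/C10.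

Step 2
Reactants: 2 [(2R,3R)-3-heptyloxiran-2-yl]methanol; 3 1,4-bis(trimethylsilyl)buta-1,3-diyne
Product: 7 trimethyl{5-[(2R,3R)-3-heptyloxiran-2-yl]penta-1,3-diyn-1-yl}silane, via lithium silylbutadiynide 4 (not isolated), via lithium alkoxide 5 (not isolated), via epoxy triflate 6 (not isolated)
Conditions: flask A: 3 (1.6 equiv), MeLi·LiBr (1.5 equiv), THF, 0 °C → rt, 3 h; flask B: 2, n-BuLi (1.0 equiv), Et2O, −78 °C, then Tf2O (1.05 equiv), −78 °C, 20 min; A into B, DMPU, −78 → −20 °C
Reagents that add atoms: methyllithium, [Li]C (lithium of 4); n-butyllithium, [Li]CCCC (lithium of 5); trifluoromethanesulfonic anhydride, O=S(=O)(OS(=O)(=O)C(F)(F)F)C(F)(F)F (triflyl group of 6)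
Why: This is an SN2 alkynylation of a primary triflate by a lithium acetylide in THF/DMPU, in which the triflate reacts at −78 °C far faster than the unactivated oxirane, alkoxide 5 does not undergo Payne rearrangement in ether at this temperature, and no C–O bond at C9/C10 is broken, so (2R,3R) is carried over unchanged.

Step 3
Reactants: 7 trimethyl{5-[(2R,3R)-3-heptyloxiran-2-yl]penta-1,3-diyn-1-yl}silane; 8 propargyl bromide (3-bromoprop-1-yne, 80 % in toluene)
Product: 10 (2R,3R)-2-heptyl-3-(octa-6,7-diene-2,4-diyn-1-yl)oxirane, via terminal diyne 9 (not isolated)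
Conditions: TBAF (1.05 equiv), AcOH (1.05 equiv), THF, −20 °C, 20 min; then 8 (1.5 equiv), Pd(PPh3)4 (5 mol %), CuI (10 mol %), i-Pr2NH (2 equiv), degassed, dark, 0 °C → rt; short neutral silica plug, stored cold as a ClCH2CH2Cl solution with BHT
Reagents that add atoms: none
Why: Buffered fluoride protodesilylation frees the sensitive diyne 9 only in solution, after which a Sonogashira-type Pd/Cu coupling of a propargylic halide takes place: zerovalent palladium adds to 8 in SN2′ fashion to give a σ-allenylpalladium bromide, which takes the diynyl group from copper and reductively eliminates to the 1,2-dien-4-yne, with no stereocentre formed or touched.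

Step 4
Reactants: 10 (2R,3R)-2-heptyl-3-(octa-6,7-diene-2,4-diyn-1-yl)oxirane; 11 linoleic acid, (9Z,12Z)-octadeca-9,12-dienoic acid
Product: 12 (3S)-8-[(2R,3R)-3-heptyloxiran-2-yl]oct-1-ene-4,6-diyn-3-yl (9Z,12Z)-octadeca-9,12-dienoate
Conditions: [Rh(cod)Cl]2 (2.5 mol %), DIOP (6 mol %, the antipode that leads to 3S), Cs2CO3 (10 mol %), 11 (1.3 equiv), ClCH2CH2Cl, 0 °C, 10 added by syringe pump over 4 h, Ar, dark; stopped at full conversion
Reagents that add atoms: none
Why: Proposed new method: branched- and enantioselective rhodium-catalysed hydroacyloxylation of a conjugated allenyl-diyne, a substrate class on which this C–O bond formation has not been shown (closest known reaction type: [Rh(cod)Cl]2/DIOP-catalysed addition of carboxylic acids to terminal alkyl allenes giving branched allylic esters); O–H oxidative addition of 11 to the monovalent rhodium–DIOP complex gives a trivalent rhodium hydrido carboxylate, the strained and unhindered terminal allene outcompetes the internal diyne and the Z-alkenes for coordination, hydride goes to the central allene carbon C2 to give a C1–C3 π-allyl bearing the slim diynyl group, and inner-sphere C–O reductive elimination through a six-membered transition state from the C1-bound σ-allyl places the carboxylate on C3 (propargylic charge stabilisation reinforces the branched preference), so the C3–O bond, the vinyl group and the 3S centre arise in one atom-economic step under ligand control, the remote C9/C10 centres having no influence and the oxirane being inert to a fatty acid at 0 °C.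

## Compound list
1 | (E)-dec-2-en-1-ol | OC/C=C/CCCCCCC | starting material
2 | [(2R,3R)-3-heptyloxiran-2-yl]methanol | OC[C@H]1O[C@@H]1CCCCCCC | intermediate
3 | 1,4-bis(trimethylsilyl)buta-1,3-diyne | C[Si](C)(C)C#CC#C[Si](C)(C)C | starting material
4 | lithium 4-(trimethylsilyl)buta-1,3-diyn-1-ide | [Li]C#CC#C[Si](C)(C)C | intermediate
5 | lithium [(2R,3R)-3-heptyloxiran-2-yl]methanolate | [Li]OC[C@H]1O[C@@H]1CCCCCCC | intermediate
6 | [(2R,3R)-3-heptyloxiran-2-yl]methyl trifluoromethanesulfonate | FC(F)(F)S(=O)(=O)OC[C@H]1O[C@@H]1CCCCCCC | intermediate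
7 | trimethyl{5-[(2R,3R)-3-heptyloxiran-2-yl]penta-1,3-diyn-1-yl}silane | C[Si](C)(C)C#CC#CC[C@H]1O[C@@H]1CCCCCCC | intermediate
8 | propargyl bromide | C#CCBr | starting material
9 | (2R,3R)-2-heptyl-3-(penta-2,4-diyn-1-yl)oxirane | C#CC#CC[C@H]1O[C@@H]1CCCCCCC | intermediate
10 | (2R,3R)-2-heptyl-3-(octa-6,7-diene-2,4-diyn-1-yl)oxirane | C=C=CC#CC#CC[C@H]1O[C@@H]1CCCCCCC | intermediate
11 | linoleic acid | OC(=O)CCCCCCC/C=C\C/C=C\CCCCC | starting material
12 | (3S)-8-[(2R,3R)-3-heptyloxiran-2-yl]oct-1-ene-4,6-diyn-3-yl (9Z,12Z)-octadeca-9,12-dienoate | C=C[C@@H](C#CC#CC[C@H]1O[C@@H]1CCCCCCC)OC(=O)CCCCCCC/C=C\C/C=C\CCCCC | target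

## Step count
Total steps: 4. Longest linear sequence: 4 (1 → 2 → 7 → 10 → 12).

## Steps most likely to fail

**Step 4 (new reaction).**
- The carboxylate may end up at C1 (linear enediyne ester) or at C5.
- The doubly activated product may re-ionise on rhodium and drift to the linear isomer or lose configuration.
- The slim diynyl group may give lower facial selectivity than alkyl allenes, and the C3 epimer cannot be removed on silica.
- Compound 10 may oligomerise.

The fallback uses known chemistry only. It sets out from 9 (step 3 stopped after the fluoride stage, aqueous work-up, used the same day) and comes back at 12. Deprotonation of 9 with n-BuLi (THF, −78 °C) gives lithium diynylide F1. This adds 1,2 to freshly distilled acrolein (AcOH quench at −78 °C) to give (3RS)-alcohol F2, 1:1 at C3. Kinetic resolution with immobilised Candida antarctica lipase B and vinyl acetate (MTBE, 30 °C, about 52 % conversion) acetylates the 3R epimer, as the Kazlauskas rule predicts with the diynyl chain as the large group and vinyl as the medium group. This gives (3R)-acetate F3 and leaves (3S)-alcohol F4, which is separated on silica. F4 is acylated with 11 under Steglich conditions (EDC·HCl, DMAP, CH2Cl2, 0 °C). The C3–O bond is not touched, so the configuration is retained and 12 results.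

**Step 3.**
- Copper-only propargylation may compete and give the skipped triyne.
- Glaser homocoupling of 9 is possible.
- Compound 10 may isomerise or decompose during coupling or purification.

The fallback sets out from 9 and comes back at 10. Cadiot–Chodkiewicz coupling of 9 with commercial 3-bromoprop-2-yn-1-ol (CuCl, NH2OH·HCl, n-BuNH2, Et2O/H2O, 0 °C) gives triynol F5. A Myers reductive transposition (PPh3, DEAD, 2-nitrobenzenesulfonohydrazide, THF, −15 °C) converts it into sulfonylhydrazine F6. On warming to 23 °C, F6 loses the sulfinic acid to give propargylic diazene F7. F7 expels N2 in a retro-ene shift that delivers hydrogen to C3 and gives the terminal allene 10 without palladium or amine base.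

**Step 2.**
- Triflate 6 may decompose.
- The conjugated and less nucleophilic diynylide may react sluggishly.
- Attack at the oxirane may compete.

The fallback sets out from 1 (with 4 made from 3 as in step 2) and comes back at 7. The oxirane is now formed after the C7–C8 bond, so step 1 is not needed. PBr3 (Et2O, 0 °C) gives (E)-1-bromodec-2-ene F8. CuI-catalysed SN2 alkynylation with 4 (THF, −30 °C → rt) gives skipped enediyne silane F9. Shi epoxidation then gives 7, using the D-fructose-derived ketone, KHSO5 as the triple salt 2KHSO5·KHSO4·K2SO4, K2CO3 buffer and MeCN/dimethoxymethane/H2O at 0 °C. This epoxidation gives R,R oxiranes from trans-disubstituted alkenes and leaves alkynes alone.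

## Further compounds
F1 | step 4 | lithium 5-[(2R,3R)-3-heptyloxiran-2-yl]penta-1,3-diyn-1-ide | [Li]C#CC#CC[C@H]1O[C@@H]1CCCCCCC
F2 | step 4 | (3RS)-8-[(2R,3R)-3-heptyloxiran-2-yl]oct-1-ene-4,6-diyn-3-ol (1:1 at C3) | C=CC(O)C#CC#CC[C@H]1O[C@@H]1CCCCCCC
F3 | step 4 | (3R)-8-[(2R,3R)-3-heptyloxiran-2-yl]oct-1-ene-4,6-diyn-3-yl acetate | C=C[C@H](C#CC#CC[C@H]1O[C@@H]1CCCCCCC)OC(C)=O
F4 | step 4 | (3S)-8-[(2R,3R)-3-heptyloxiran-2-yl]oct-1-ene-4,6-diyn-3-ol | C=C[C@@H](C#CC#CC[C@H]1O[C@@H]1CCCCCCC)O
F5 | step 3 | 8-[(2R,3R)-3-heptyloxiran-2-yl]octa-2,4,6-triyn-1-ol | OCC#CC#CC#CC[C@H]1O[C@@H]1CCCCCCC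
F6 | step 3 | N-{8-[(2R,3R)-3-heptyloxiran-2-yl]octa-2,4,6-triyn-1-yl}-2-nitrobenzenesulfonohydrazide | NN(CC#CC#CC#CC[C@H]1O[C@@H]1CCCCCCC)S(=O)(=O)c1ccccc1[N+](=O)[O-]
F7 | step 3 | {8-[(2R,3R)-3-heptyloxiran-2-yl]octa-2,4,6-triyn-1-yl}diazene | N=NCC#CC#CC#CC[C@H]1O[C@@H]1CCCCCCC
F8 | step 2 | (E)-1-bromodec-2-ene | BrC/C=C/CCCCCCC
F9 | step 2 | trimethyl[(6E)-tetradec-6-ene-1,3-diyn-1-yl]silane | C[Si](C)(C)C#CC#CC/C=C/CCCCCCC
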